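**Retrosynthetic overview**
1. The strategy rests on ring C: C2 is a bare CH2 between O1 and the fully substituted carbinol C3, which carries OH, ring B and the C4 carbonyl. The C3 oxygen, C3 and C2 are therefore read as a 2-aryl-2-aroyloxirane, and ring C is disconnected at O1–C2, the oxirane CH2 being opened by a ring-A ortho phenoxide.
2. The oxirane comes from catalytic asymmetric nucleophilic epoxidation of a 1,2-diarylpropenone; this sets C3 and leaves the isolated vinyl group alone.
3. The enone comes from a Nozaki–Hiyama–Kishi coupling (C3–C4 bond) of a ring-B 1-arylvinyl triflate with tris-silylated phloroglucinaldehyde, then oxidation. No strong acid or base is used, so ring-A silyl ethers and ring-B MOM ethers can coexist.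
4. Ring B comes from gallacetophenone by 4-O-prenylation, MOM protection, aromatic Claisen rearrangement (1,1-dimethylallyl at C5') and O-methylation; its acetyl group supplies C3 and C2.
5. Rings A and B are bought as arenes; ring C is the only ring formed (step 10), and MOM removal ends the route.

Key step: step 10

Assumption: the sense of induction of the scandium/N,N′-dioxide catalyst in step 9 cannot be predicted with certainty for this substrate; whichever enantiomer of the pipecolic-acid-derived ligand delivers the (R)-oxirane is to be used, as shown by a first run.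

**Step 1**
Reactants: 1 gallacetophenone; 2 prenyl bromide
Product: 3 1-[2,3-dihydroxy-4-(3-methylbut-2-enyloxy)phenyl]ethan-1-one
Conditions: 2 (1.1 equiv), NaHCO3, NaI (cat.), DMF, 40 °C
Reagents that add atoms: none
Why: Williamson etherification with a weak base should be selective for the 4-OH, which is para to the acetyl group and the most acidic, whereas the 2-OH is locked in a hydrogen bond to the carbonyl and the 3-OH is flanked on both sides.

**Step 2**
Reactants: 3 1-[2,3-dihydroxy-4-(3-methylbut-2-enyloxy)phenyl]ethan-1-one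
Product: 4 1-[2,3-bis(methoxymethoxy)-4-(3-methylbut-2-enyloxy)phenyl]ethan-1-one
Conditions: NaH (2.2 equiv), MOMCl (2.4 equiv), DMF, 0 °C → rt
Reagents that add atoms: chloromethyl methyl ether (MOMCl), COCCl
Why: O-alkylation of both sodium phenoxides with the chloromethyl ether (MOM acetal formation), the sodium salt being needed to cap the chelated 2-OH.

**Step 3**
Reactants: 4 1-[2,3-bis(methoxymethoxy)-4-(3-methylbut-2-enyloxy)phenyl]ethan-1-one
Product: 6 4-acetyl-2,3-bis(methoxymethoxy)-6-(2-methylbut-3-en-2-yl)phenyl acetate, via Claisen phenol 5 (not isolated)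
Conditions: Ac2O (3 equiv), PhNEt2, 190 °C, sealed tube
Reagents that add atoms: acetic anhydride, CC(=O)OC(C)=O
Why: The aromatic Claisen rearrangement can only end at C5 because the other ortho carbon (C3) and the para carbon (C1) are substituted, and acetylation of the new phenol in the flask blocks the abnormal Claisen and cyclisation pathways of o-(1,1-dimethylallyl)phenols.

**Step 4**
Reactants: 6 4-acetyl-2,3-bis(methoxymethoxy)-6-(2-methylbut-3-en-2-yl)phenyl acetate
Product: 8 1-[4-methoxy-2,3-bis(methoxymethoxy)-5-(2-methylbut-3-en-2-yl)phenyl]ethan-1-one, via potassium phenoxide 7 (not isolated)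
Conditions: K2CO3 (2 equiv), MeOH, rt; solvent exchanged for DMF, MeI (1.5 equiv), rt → 40 °C
Reagents that add atoms: iodomethane, CI
Why: Transesterification of the aryl acetate with K2CO3/MeOH leaves the phenol as its potassium salt, since the para-acetyl group makes it acidic enough to be held as the phenoxide, and this salt undergoes Williamson methylation in the same pot with the small electrophile despite its two ortho neighbours.

**Step 5**
Reactants: 8 1-[4-methoxy-2,3-bis(methoxymethoxy)-5-(2-methylbut-3-en-2-yl)phenyl]ethan-1-one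
Product: 9 1-[4-methoxy-2,3-bis(methoxymethoxy)-5-(2-methylbut-3-en-2-yl)phenyl]ethenyl trifluoromethanesulfonate
Conditions: KN(SiMe3)2 (1.05 equiv), THF, −78 °C; PhNTf2, −78 → 0 °C; chromatography on Et3N-treated silica
Reagents that add atoms: N-phenylbis(trifluoromethanesulfonimide), O=S(=O)(N(c1ccccc1)S(=O)(=O)C(F)(F)F)C(F)(F)F
Why: Enol triflate formation: the acetyl methyl is the only enolisable position, and O-sulfonylation of the potassium enolate at low temperature with no more than a slight excess of base should avoid elimination to the arylalkyne.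

**Step 6**
Reactants: 10 2,4,6-trihydroxybenzaldehyde
Product: 11 2,4,6-tris(triisopropylsilyloxy)benzaldehyde
Conditions: TIPSOTf (3.6 equiv), 2,6-lutidine, CH2Cl2, 0 °C → rt
Reagents that add atoms: triisopropylsilyl trifluoromethanesulfonate, CC(C)[Si](OS(=O)(=O)C(F)(F)F)(C(C)C)C(C)C
Why: O-silylation with the silyl triflate and a hindered base is forceful enough to cap the two chelated ortho hydroxyls as well as the para one.

**Step 7**
Reactants: 9 1-[4-methoxy-2,3-bis(methoxymethoxy)-5-(2-methylbut-3-en-2-yl)phenyl]ethenyl trifluoromethanesulfonate; 11 2,4,6-tris(triisopropylsilyloxy)benzaldehyde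
Product: 12 rac-2-[4-methoxy-2,3-bis(methoxymethoxy)-5-(2-methylbut-3-en-2-yl)phenyl]-1-[2,4,6-tris(triisopropylsilyloxy)phenyl]prop-2-en-1-ol
Conditions: 9 (1.5 equiv), CrCl2 (4 equiv), NiCl2 (2 mol %), DMF, rt, argon; pH 7 work-up, crude taken into step 8
Reagents that add atoms: none
Why: Nozaki–Hiyama–Kishi coupling, in which zerovalent nickel inserts into the vinyl C–OTf bond and the alkenylchromium species formed by transmetalation adds to the aldehyde without touching silyl ethers, MOM acetals or the isolated vinyl group; the carbinol centre forms racemic and is erased in step 8.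

**Step 8**
Reactants: 12 rac-2-[4-methoxy-2,3-bis(methoxymethoxy)-5-(2-methylbut-3-en-2-yl)phenyl]-1-[2,4,6-tris(triisopropylsilyloxy)phenyl]prop-2-en-1-ol
Product: 13 2-[4-methoxy-2,3-bis(methoxymethoxy)-5-(2-methylbut-3-en-2-yl)phenyl]-1-[2,4,6-tris(triisopropylsilyloxy)phenyl]prop-2-en-1-one
Conditions: Dess–Martin periodinane, NaHCO3, CH2Cl2, 0 °C → rt
Reagents that add atoms: none
Why: Dess–Martin oxidation of a benzylic and allylic secondary alcohol, buffered so that the ionisable carbinol and the acetals see no acid.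

**Step 9**
Reactants: 13 2-[4-methoxy-2,3-bis(methoxymethoxy)-5-(2-methylbut-3-en-2-yl)phenyl]-1-[2,4,6-tris(triisopropylsilyloxy)phenyl]prop-2-en-1-one
Product: 14 {(2R)-2-[4-methoxy-2,3-bis(methoxymethoxy)-5-(2-methylbut-3-en-2-yl)phenyl]oxiran-2-yl}[2,4,6-tris(triisopropylsilyloxy)phenyl]methanone
Conditions: Sc(OTf)3 (10 mol %), C2-symmetric N,N′-dioxide ligand from pipecolic acid with 2,6-diisopropylanilide arms and a propane-1,3-diyl linker (10 mol %; ligand enantiomer chosen for the (2R)-oxirane), 35% aq. H2O2 (3 equiv), THF, 0 °C → rt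
Reagents that add atoms: hydrogen peroxide, OO
Why: Chiral-Lewis-acid-catalysed Weitz–Scheffer epoxidation, a reaction type established for alpha-substituted vinyl aryl ketones, in which H2O2 adds to the CH2 terminus of the scandium-bound enone and the peroxy enolate closes on the face left open by the ligand (catalyst control of the new quaternary centre), while the nucleophilic oxidant ignores the isolated vinyl group.

**Step 10**
Reactants: 14 {(2R)-2-[4-methoxy-2,3-bis(methoxymethoxy)-5-(2-methylbut-3-en-2-yl)phenyl]oxiran-2-yl}[2,4,6-tris(triisopropylsilyloxy)phenyl]methanone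
Product: 16 (3R)-3,5,7-trihydroxy-3-[4-methoxy-2,3-bis(methoxymethoxy)-5-(2-methylbut-3-en-2-yl)phenyl]-2,3-dihydro-4H-chromen-4-one, via triphenol oxirane 15 (not isolated)
Conditions: Bu4NF (3.5 equiv), THF, 0 °C → rt, argon; aq. NH4Cl
Reagents that add atoms: none
Why: Fluoride cleaves the three aryl O–Si bonds, and the tetrabutylammonium phenoxide ortho to the ketone attacks the unsubstituted oxirane carbon from the backside, so the CH2–O bond of the oxirane breaks, O1–C2 forms and the oxirane oxygen stays on C3 as the alkoxide that becomes the tertiary hydroxyl on work-up. The closest known reaction type is the base-mediated cyclisation of 2'-hydroxyaryl epoxy ketones to 3-hydroxychromanones in the Algar–Flynn–Oyamada manifold. The pyranone ring closes in the 6-endo-tet mode, and because the two ortho oxygens of ring A are equivalent either one gives the same chromanone. No stereocentre is created: the C3–O bond is never broken and C3 carries no hydrogen, so the configuration set in step 9 passes through unchanged. The selectivity needed is attack at CH2 (6-endo) instead of at C3 (5-exo, leading to a 2-aryl-2-(hydroxymethyl)benzofuran-3-one); it is secured because C3 is fully substituted and closed to SN2 attack under basic, non-ionising conditions, while the MOM ethers keep the ring-B oxygens from acting as nucleophiles.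

**Step 11**
Reactants: 16 (3R)-3,5,7-trihydroxy-3-[4-methoxy-2,3-bis(methoxymethoxy)-5-(2-methylbut-3-en-2-yl)phenyl]-2,3-dihydro-4H-chromen-4-one
Product: 17 (3R)-3-[2,3-dihydroxy-4-methoxy-5-(2-methylbut-3-en-2-yl)phenyl]-3,5,7-trihydroxy-2,3-dihydro-4H-chromen-4-one
Conditions: HCl (1.25 M in MeOH), 0 °C → rt
Reagents that add atoms: none
Why: Acid-catalysed acetal exchange with methanol removes both phenolic MOM groups, and the C3 carbinol should survive because its ionisation would place a cation next to the C4 carbonyl and the 1,1-dimethylallyl group has no free ortho hydroxyl to cyclise onto.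

**Compound list**
1 | gallacetophenone, 1-(2,3,4-trihydroxyphenyl)ethan-1-one | CC(=O)c1ccc(O)c(O)c1O | starting material
2 | prenyl bromide, 1-bromo-3-methylbut-2-ene | CC(C)=CCBr | starting material
3 | 1-[2,3-dihydroxy-4-(3-methylbut-2-enyloxy)phenyl]ethan-1-one | CC(=O)c1ccc(OCC=C(C)C)c(O)c1O | intermediate
4 | 1-[2,3-bis(methoxymethoxy)-4-(3-methylbut-2-enyloxy)phenyl]ethan-1-one | CC(=O)c1ccc(OCC=C(C)C)c(OCOC)c1OCOC | intermediate
5 | 1-[4-hydroxy-2,3-bis(methoxymethoxy)-5-(2-methylbut-3-en-2-yl)phenyl]ethan-1-one (not isolated) | CC(=O)c1cc(C(C)(C)C=C)c(O)c(OCOC)c1OCOC | intermediate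
6 | 4-acetyl-2,3-bis(methoxymethoxy)-6-(2-methylbut-3-en-2-yl)phenyl acetate | CC(=O)Oc1c(C(C)(C)C=C)cc(C(C)=O)c(OCOC)c1OCOC | intermediate
7 | potassium 4-acetyl-2,3-bis(methoxymethoxy)-6-(2-methylbut-3-en-2-yl)phenolate (not isolated) | CC(=O)c1cc(C(C)(C)C=C)c([O-])c(OCOC)c1OCOC.[K+] | intermediate
8 | 1-[4-methoxy-2,3-bis(methoxymethoxy)-5-(2-methylbut-3-en-2-yl)phenyl]ethan-1-one | CC(=O)c1cc(C(C)(C)C=C)c(OC)c(OCOC)c1OCOC | intermediate
9 | 1-[4-methoxy-2,3-bis(methoxymethoxy)-5-(2-methylbut-3-en-2-yl)phenyl]ethenyl trifluoromethanesulfonate | C=C(OS(=O)(=O)C(F)(F)F)c1cc(C(C)(C)C=C)c(OC)c(OCOC)c1OCOC | intermediate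
10 | 2,4,6-trihydroxybenzaldehyde | O=Cc1c(O)cc(O)cc1O | starting material
11 | 2,4,6-tris(triisopropylsilyloxy)benzaldehyde | O=Cc1c(O[Si](C(C)C)(C(C)C)C(C)C)cc(O[Si](C(C)C)(C(C)C)C(C)C)cc1O[Si](C(C)C)(C(C)C)C(C)C | intermediate
12 | racemic allylic alcohol, 2-(ring-B aryl)-1-[2,4,6-tris(triisopropylsilyloxy)phenyl]prop-2-en-1-ol | C=C(C(O)c1c(O[Si](C(C)C)(C(C)C)C(C)C)cc(O[Si](C(C)C)(C(C)C)C(C)C)cc1O[Si](C(C)C)(C(C)C)C(C)C)c1cc(C(C)(C)C=C)c(OC)c(OCOC)c1OCOC | intermediate
13 | enone, 2-(ring-B aryl)-1-[2,4,6-tris(triisopropylsilyloxy)phenyl]prop-2-en-1-one | C=C(C(=O)c1c(O[Si](C(C)C)(C(C)C)C(C)C)cc(O[Si](C(C)C)(C(C)C)C(C)C)cc1O[Si](C(C)C)(C(C)C)C(C)C)c1cc(C(C)(C)C=C)c(OC)c(OCOC)c1OCOC | intermediate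
14 | (2R)-oxirane, [(2R)-2-(ring-B aryl)oxiran-2-yl][2,4,6-tris(triisopropylsilyloxy)phenyl]methanone | O=C(c1c(O[Si](C(C)C)(C(C)C)C(C)C)cc(O[Si](C(C)C)(C(C)C)C(C)C)cc1O[Si](C(C)C)(C(C)C)C(C)C)[C@@]1(c2cc(C(C)(C)C=C)c(OC)c(OCOC)c2OCOC)CO1 | intermediate
15 | [(2R)-2-(ring-B aryl)oxiran-2-yl](2,4,6-trihydroxyphenyl)methanone (not isolated) | O=C(c1c(O)cc(O)cc1O)[C@@]1(c2cc(C(C)(C)C=C)c(OC)c(OCOC)c2OCOC)CO1 | intermediate
16 | (3R)-3,5,7-trihydroxy-3-[4-methoxy-2,3-bis(methoxymethoxy)-5-(2-methylbut-3-en-2-yl)phenyl]-2,3-dihydro-4H-chromen-4-one | C=CC(C)(C)c1cc([C@@]2(O)COc3cc(O)cc(O)c3C2=O)c(OCOC)c(OCOC)c1OC | intermediate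
17 | (3R)-3-[2,3-dihydroxy-4-methoxy-5-(2-methylbut-3-en-2-yl)phenyl]-3,5,7-trihydroxy-2,3-dihydro-4H-chromen-4-one | C=CC(C)(C)c1cc([C@@]2(O)COc3cc(O)cc(O)c3C2=O)c(O)c(O)c1OC | target

("Ring-B aryl" in 12–15 is 4-methoxy-2,3-bis(methoxymethoxy)-5-(2-methylbut-3-en-2-yl)phenyl.)

**Totals**
Total step count: 11. Longest linear sequence: 10 steps (steps 1–5, then 7–11); step 6 is a one-step branch.

**Steps most likely to fail**

Step 9. Enantiofacial control may be poor or turnover slow, because the carbonyl that must bind scandium is shielded by two ortho silyloxy groups and the stereocentre is fixed only when the peroxy enolate closes. The fallback sets out from the racemic allylic alcohol 12 and replaces conjugate epoxidation by a hydroxyl-directed one. A Sharpless kinetic resolution (Ti(OiPr)4, L-(+)-diisopropyl tartrate, t-BuOOH, 4 Å MS, CH2Cl2, −20 °C, run to about half conversion) should epoxidise only the allylic double bond of the fast-reacting enantiomer. By the empirical face rule for L-(+)-tartrate this gives the anti epoxy alcohol with an (S)-carbinol and a (2R)-oxirane, F1. Buffered Dess–Martin oxidation of F1 returns to the route at 14.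

Step 10. After desilylation the intended closure may be overtaken by opening of the oxirane by fluoride, by acyloin-type rearrangement of the tertiary alkoxide, or by air oxidation of the electron-rich phenoxides. The fallback sets out from enone 13 and makes ring C before the carbinol. Bu4NF in THF should desilylate 13 and trigger 6-endo-trig oxa-Michael closure to the racemic 5,7-dihydroxyisoflavanone F2. TBSOTf and 2,6-lutidine give the 5,7-bis(tert-butyldimethylsilyl) ether F3. Its sodium enolate (NaN(SiMe3)2, THF, −78 °C) is hydroxylated with the enantiomer of (camphorsulfonyl)oxaziridine that delivers the (3R)-alcohol, giving F4 under reagent control. Bu4NF then returns to the route at 16.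

Step 7. Addition of the alkenylchromium species to the doubly ortho-silyloxylated aldehyde may be sluggish, with reduction of the triflate or ionisation of the very electron-rich carbinol taking over. The fallback sets out from ketone 8 and uses a polar organometallic instead of the nickel/chromium redox couple. 2,4,6-Triisopropylbenzenesulfonyl hydrazide (MeOH, rt) gives the trisylhydrazone F5. A Shapiro reaction (n-BuLi, 2.2 equiv, THF, −78 → 0 °C) generates the 1-arylvinyllithium F6. After transmetalation with CeCl3 at −78 °C, F6 is added to aldehyde 11 and quenched cold, returning to the route at 12.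

**Further compounds**
F1 | step 9 | (S)-[(2R)-2-(ring-B aryl)oxiran-2-yl][2,4,6-tris(triisopropylsilyloxy)phenyl]methanol | O[C@@H](c1c(O[Si](C(C)C)(C(C)C)C(C)C)cc(O[Si](C(C)C)(C(C)C)C(C)C)cc1O[Si](C(C)C)(C(C)C)C(C)C)[C@@]1(c2cc(C(C)(C)C=C)c(OC)c(OCOC)c2OCOC)CO1
F2 | step 10 | rac-5,7-dihydroxy-3-[4-methoxy-2,3-bis(methoxymethoxy)-5-(2-methylbut-3-en-2-yl)phenyl]-2,3-dihydro-4H-chromen-4-one | C=CC(C)(C)c1cc(C2COc3cc(O)cc(O)c3C2=O)c(OCOC)c(OCOC)c1OC
F3 | step 10 | rac-5,7-bis(tert-butyldimethylsilyloxy)-3-[4-methoxy-2,3-bis(methoxymethoxy)-5-(2-methylbut-3-en-2-yl)phenyl]-2,3-dihydro-4H-chromen-4-one | C=CC(C)(C)c1cc(C2COc3cc(O[Si](C)(C)C(C)(C)C)cc(O[Si](C)(C)C(C)(C)C)c3C2=O)c(OCOC)c(OCOC)c1OC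
F4 | step 10 | (3R)-5,7-bis(tert-butyldimethylsilyloxy)-3-hydroxy-3-[4-methoxy-2,3-bis(methoxymethoxy)-5-(2-methylbut-3-en-2-yl)phenyl]-2,3-dihydro-4H-chromen-4-one | C=CC(C)(C)c1cc([C@@]2(O)COc3cc(O[Si](C)(C)C(C)(C)C)cc(O[Si](C)(C)C(C)(C)C)c3C2=O)c(OCOC)c(OCOC)c1OC
F5 | step 7 | 2,4,6-triisopropylbenzenesulfonyl hydrazone of ketone 8 | CC(=NNS(=O)(=O)c1c(C(C)C)cc(C(C)C)cc1C(C)C)c1cc(C(C)(C)C=C)c(OC)c(OCOC)c1OCOC
F6 | step 7 | 1-[4-methoxy-2,3-bis(methoxymethoxy)-5-(2-methylbut-3-en-2-yl)phenyl]ethenyllithium | [Li]C(=C)c1cc(C(C)(C)C=C)c(OC)c(OCOC)c1OCOC
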